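**Retrosynthetic overview**

1. The target comes from its 7,7'-dibenzyl ether carrying a bromine at C8 of the chroman (one hydrogenolysis removes all three groups). That compound comes from its chroman-4-carboxylic acid by reductive decarboxylation.
2. Ring D is cut at C4–C4a and C2–C3 together. A decarboxylative radical (4+2) annulation joins the α-aryloxyisobutyric acid hung on the 4'-oxygen of the finished isoflavone with acrylic acid, a two-carbon unit whose carboxyl group is a removable activator.
3. Enabling feature: in ring D the ether oxygen O1 carries the quaternary C2 with its two methyl groups, so C2 can be generated as a tertiary α-aryloxy radical from a carboxylic acid. O1 sits on ring B ortho to the electron-rich C–H carbon C3' (the later C4a, flanked by the 2'-OMe and O1). The other ortho carbon, C5', is blocked by bromine.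
4. Ring C comes from a 2'-hydroxychalcone by hypervalent-iodine 1,2-aryl shift and acid ring closure. The chalcone comes from a Claisen–Schmidt condensation of 4-benzyloxy-2-hydroxyacetophenone with a benzaldehyde made from 2,4-dihydroxy-6-methoxybenzaldehyde (O-alkylation, bromination, benzylation).
5. Ring order: rings A and B are bought; ring C closes in step 5; ring D closes in step 6.

Key step: step 6

Assumption: 2,4-dihydroxy-6-methoxybenzaldehyde (1) is treated as a purchasable catalogue compound.

**Route**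

Step 1
Reactants: 1 2,4-dihydroxy-6-methoxybenzaldehyde; 2 tert-butyl 2-bromo-2-methylpropanoate
Product: 3 tert-butyl 2-(4-formyl-3-hydroxy-5-methoxyphenoxy)-2-methylpropanoate
Conditions: Cs2CO3 (1.2 equiv), 2 (2 equiv), DMF, 60 °C
Reagents that add atoms: none
Why: Williamson-type O-alkylation of a phenoxide by an α-bromoisobutyrate (the fibrate alkylation) should take place only at the 4-OH, which is the more acidic hydroxyl and is not held in the hydrogen bond to the aldehyde that deactivates the 2-OH; no stereocenter is formed.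

Step 2
Reactants: 3 tert-butyl 2-(4-formyl-3-hydroxy-5-methoxyphenoxy)-2-methylpropanoate
Product: 4 tert-butyl 2-(2-bromo-4-formyl-3-hydroxy-5-methoxyphenoxy)-2-methylpropanoate
Conditions: NBS (1.0 equiv), CH2Cl2, 0 °C
Reagents that add atoms: N-bromosuccinimide O=C1CCC(=O)N1Br
Why: Electrophilic aromatic bromination in which the free, aldehyde-chelated hydroxyl directs the bromine to its own ortho position, as is usual for 2-hydroxy-4,6-dialkoxyaryl carbonyl compounds, so that the carbon that becomes C5' of ring B (C8 of the chroman) is blocked; no stereocenter is formed.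

Step 3
Reactants: 4 tert-butyl 2-(2-bromo-4-formyl-3-hydroxy-5-methoxyphenoxy)-2-methylpropanoate
Product: 5 tert-butyl 2-[3-(benzyloxy)-2-bromo-4-formyl-5-methoxyphenoxy]-2-methylpropanoate
Conditions: BnBr (1.5 equiv), K2CO3 (2 equiv), n-Bu4NI (cat.), DMF, 60 °C
Reagents that add atoms: benzyl bromide BrCc1ccccc1
Why: Williamson ether synthesis; the benzyl ether removes the acidic phenol that would deactivate the aldehyde as a phenoxide in step 4 and be oxidised in step 5.

Step 4
Reactants: 5 tert-butyl 2-[3-(benzyloxy)-2-bromo-4-formyl-5-methoxyphenoxy]-2-methylpropanoate; 6 1-[4-(benzyloxy)-2-hydroxyphenyl]ethan-1-one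
Product: 7 tert-butyl 2-[3-(benzyloxy)-4-{(1E)-3-[4-(benzyloxy)-2-hydroxyphenyl]-3-oxoprop-1-en-1-yl}-2-bromo-5-methoxyphenoxy]-2-methylpropanoate
Conditions: KOH (50% aq.), EtOH, rt, 48 h
Reagents that add atoms: none
Why: Claisen–Schmidt (crossed aldol) condensation of the acetophenone enolate with the non-enolisable aldehyde, the E1cB dehydration giving the thermodynamically favoured E-enone, while the hindered tert-butyl ester resists hydroxide.

Step 5
Reactants: 7 tert-butyl 2-[3-(benzyloxy)-4-{(1E)-3-[4-(benzyloxy)-2-hydroxyphenyl]-3-oxoprop-1-en-1-yl}-2-bromo-5-methoxyphenoxy]-2-methylpropanoate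
Product: 9 2-{3-(benzyloxy)-4-[7-(benzyloxy)-4-oxo-4H-chromen-3-yl]-2-bromo-5-methoxyphenoxy}-2-methylpropanoic acid, via β-keto dimethyl acetal 8 (not isolated)
Conditions: PhI(OH)OTs (1.2 equiv), HC(OMe)3/MeOH (1:3), rt; evaporate; then TFA/CH2Cl2 (1:1), rt
Reagents that add atoms: none
Why: Hypervalent-iodine oxidative rearrangement of a 2'-hydroxychalcone (methoxy-iodination of the enone, then 1,2-shift of the electron-rich ring B through a phenonium ion to the β-keto acetal), followed by acid-promoted closure of ring C by the phenol on the acetal carbon with loss of methanol and simultaneous acidolysis of the tert-butyl ester; the stereocenter of 8 is destroyed on aromatisation.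

Step 6
Reactants: 9 2-{3-(benzyloxy)-4-[7-(benzyloxy)-4-oxo-4H-chromen-3-yl]-2-bromo-5-methoxyphenoxy}-2-methylpropanoic acid; 10 acrylic acid
Product: 12 7-(benzyloxy)-6-[7-(benzyloxy)-4-oxo-4H-chromen-3-yl]-8-bromo-5-methoxy-2,2-dimethylchromane-4-carboxylic acid (racemic), via N-hydroxyphthalimide ester 11 (not isolated)
Conditions: N-hydroxyphthalimide (1.1 equiv), DIC (1.1 equiv), DMAP (5 mol %), CH2Cl2, rt; filter, evaporate; then 10 (3 equiv), fac-Ir(ppy)3 (1 mol %), MeCN, blue LEDs (450 nm), rt
Reagents that add atoms: none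
Why: Excited fac-Ir(ppy)3 transfers an electron to ester 11, which loses phthalimide anion and CO2 to give the tertiary α-aryloxy radical at the future C2; this nucleophilic radical adds to the CH2 terminus of acrylic acid (C2–C3 bond), the resulting electrophilic α-carboxyalkyl radical attacks the electron-rich ring-B carbon C3' (C4–C4a bond), and oxidation of the cyclohexadienyl radical by the oxidised photocatalyst (tetravalent iridium) with loss of a proton restores the arene. The closest known reaction type is the photoredox (4+2) radical annulation of N-(acyloxy)phthalimides of aryloxyacetic acids with electron-poor olefins to chromans (Giese addition followed by homolytic aromatic substitution). Ring D closes in a six-membered mode by ortho attack of the C4 radical on the arene (6-exo-trig with respect to the C3'=C2' bond). The new C4 stereocenter forms without control as a racemate, which is of no consequence because step 7 removes the carboxyl group. The step needs ring closure at C3' only, and this is secured because the other carbon ortho to the ether oxygen (C5') carries bromine, where ipso attack is sterically disfavoured. The polarity sequence (nucleophilic radical, electron-poor olefin, electrophilic radical, electron-rich arene) should keep the radicals from adding to a second olefin or to the chromone.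

Step 7
Reactants: 12 7-(benzyloxy)-6-[7-(benzyloxy)-4-oxo-4H-chromen-3-yl]-8-bromo-5-methoxy-2,2-dimethylchromane-4-carboxylic acid
Product: 14 7-(benzyloxy)-3-[7-(benzyloxy)-8-bromo-5-methoxy-2,2-dimethylchroman-6-yl]-4H-chromen-4-one, via N-hydroxyphthalimide ester 13 (not isolated)
Conditions: N-hydroxyphthalimide (1.1 equiv), DIC (1.1 equiv), DMAP (5 mol %), CH2Cl2, rt; then Ru(bpy)3Cl2·6H2O (1 mol %), Hantzsch ester (1.5 equiv), t-BuSH (0.2 equiv), CH2Cl2, blue LEDs, rt
Reagents that add atoms: none
Why: Okada-type reductive decarboxylation of an N-(acyloxy)phthalimide: single-electron reduction by the photoreduced Ru(bpy)3Cl2 catalyst releases CO2 and a benzylic C4 radical that takes a hydrogen atom from the thiol/Hantzsch ester, which erases the C4 stereocenter and leaves the plain CH2–CH2 unit.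

Step 8
Reactants: 14 7-(benzyloxy)-3-[7-(benzyloxy)-8-bromo-5-methoxy-2,2-dimethylchroman-6-yl]-4H-chromen-4-one
Product: 15 7-hydroxy-3-(7-hydroxy-5-methoxy-2,2-dimethylchroman-6-yl)-4H-chromen-4-one (glycyrrhizaisoflavone C)
Conditions: H2 (1 atm), 10% Pd/C, NaOAc (2 equiv), EtOAc/MeOH (1:1), rt
Reagents that add atoms: none
Why: Catalytic hydrogenolysis cleaves both benzyl ethers and the aryl C–Br bond (NaOAc takes up HBr), while the C2=C3 bond of the chromone, a vinylogous ester, is reduced much more slowly and should be spared by stopping at the calculated hydrogen uptake.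

**Compound list**

1 | 2,4-dihydroxy-6-methoxybenzaldehyde | COc1cc(O)cc(O)c1C=O | starting material
2 | tert-butyl 2-bromo-2-methylpropanoate | CC(C)(Br)C(=O)OC(C)(C)C | starting material
3 | tert-butyl 2-(4-formyl-3-hydroxy-5-methoxyphenoxy)-2-methylpropanoate | COc1cc(OC(C)(C)C(=O)OC(C)(C)C)cc(O)c1C=O | intermediate
4 | tert-butyl 2-(2-bromo-4-formyl-3-hydroxy-5-methoxyphenoxy)-2-methylpropanoate | COc1cc(OC(C)(C)C(=O)OC(C)(C)C)c(Br)c(O)c1C=O | intermediate
5 | tert-butyl 2-[3-(benzyloxy)-2-bromo-4-formyl-5-methoxyphenoxy]-2-methylpropanoate | COc1cc(OC(C)(C)C(=O)OC(C)(C)C)c(Br)c(OCc2ccccc2)c1C=O | intermediate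
6 | 1-[4-(benzyloxy)-2-hydroxyphenyl]ethan-1-one | CC(=O)c1ccc(OCc2ccccc2)cc1O | starting material
7 | tert-butyl 2-[3-(benzyloxy)-4-{(1E)-3-[4-(benzyloxy)-2-hydroxyphenyl]-3-oxoprop-1-en-1-yl}-2-bromo-5-methoxyphenoxy]-2-methylpropanoate | COc1cc(OC(C)(C)C(=O)OC(C)(C)C)c(Br)c(OCc2ccccc2)c1/C=C/C(=O)c1ccc(OCc2ccccc2)cc1O | intermediate
8 | tert-butyl 2-[3-(benzyloxy)-4-{1-[4-(benzyloxy)-2-hydroxyphenyl]-3,3-dimethoxy-1-oxopropan-2-yl}-2-bromo-5-methoxyphenoxy]-2-methylpropanoate (racemic, not isolated) | COc1cc(OC(C)(C)C(=O)OC(C)(C)C)c(Br)c(OCc2ccccc2)c1C(C(OC)OC)C(=O)c1ccc(OCc2ccccc2)cc1O | intermediate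
9 | 2-{3-(benzyloxy)-4-[7-(benzyloxy)-4-oxo-4H-chromen-3-yl]-2-bromo-5-methoxyphenoxy}-2-methylpropanoic acid | COc1cc(OC(C)(C)C(=O)O)c(Br)c(OCc2ccccc2)c1-c1coc2cc(OCc3ccccc3)ccc2c1=O | intermediate
10 | acrylic acid | C=CC(=O)O | starting material
11 | 1,3-dioxoisoindolin-2-yl 2-{3-(benzyloxy)-4-[7-(benzyloxy)-4-oxo-4H-chromen-3-yl]-2-bromo-5-methoxyphenoxy}-2-methylpropanoate (not isolated) | COc1cc(OC(C)(C)C(=O)ON2C(=O)c3ccccc3C2=O)c(Br)c(OCc2ccccc2)c1-c1coc2cc(OCc3ccccc3)ccc2c1=O | intermediate
12 | 7-(benzyloxy)-6-[7-(benzyloxy)-4-oxo-4H-chromen-3-yl]-8-bromo-5-methoxy-2,2-dimethylchromane-4-carboxylic acid (racemic) | COc1c2C(C(=O)O)CC(C)(C)Oc2c(Br)c(OCc2ccccc2)c1-c1coc2cc(OCc3ccccc3)ccc2c1=O | intermediate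
13 | 1,3-dioxoisoindolin-2-yl 7-(benzyloxy)-6-[7-(benzyloxy)-4-oxo-4H-chromen-3-yl]-8-bromo-5-methoxy-2,2-dimethylchromane-4-carboxylate (racemic, not isolated) | COc1c2C(C(=O)ON3C(=O)c4ccccc4C3=O)CC(C)(C)Oc2c(Br)c(OCc2ccccc2)c1-c1coc2cc(OCc3ccccc3)ccc2c1=O | intermediate
14 | 7-(benzyloxy)-3-[7-(benzyloxy)-8-bromo-5-methoxy-2,2-dimethylchroman-6-yl]-4H-chromen-4-one | COc1c2CCC(C)(C)Oc2c(Br)c(OCc2ccccc2)c1-c1coc2cc(OCc3ccccc3)ccc2c1=O | intermediate
15 | 7-hydroxy-3-(7-hydroxy-5-methoxy-2,2-dimethylchroman-6-yl)-4H-chromen-4-one (glycyrrhizaisoflavone C; achiral) | COc1c2CCC(C)(C)Oc2cc(O)c1-c1coc2cc(O)ccc2c1=O | target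

**Step count and risks**

Total step count: 8. Longest linear sequence: 8 steps (1 to 15); 2, 6 and 10 are purchased building blocks.

Steps most likely to fail:

1. Step 6. The homolytic aromatic substitution at the crowded C3' (between the methoxy group and the ether oxygen) may be too slow. The adduct radical would then be lost to oligomerisation with further acrylic acid, or the tertiary α-aryloxy radical would be oxidised before it adds, with loss of the side chain. The fallback sets out from 9 and comes back at 15, and it closes ring D by the classical propargyl ether route.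
 - Photoredox decarboxylative alkynylation of 9 with 1-[(triisopropylsilyl)ethynyl]-1,2-benziodoxol-3(1H)-one ([Ir(dF(CF3)ppy)2(dtbbpy)]PF6, caesium benzoate CsO2CPh, 1,2-dichloroethane, blue LEDs) should give the silylated propargyl ether 7-(benzyloxy)-3-[2-(benzyloxy)-3-bromo-6-methoxy-4-{[2-methyl-4-(triisopropylsilyl)but-3-yn-2-yl]oxy}phenyl]-4H-chromen-4-one F1.
 - TBAF in THF should free the aryl 1,1-dimethylpropargyl ether 7-(benzyloxy)-3-{2-(benzyloxy)-3-bromo-6-methoxy-4-[(2-methylbut-3-yn-2-yl)oxy]phenyl}-4H-chromen-4-one F2.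
 - Heating in N,N-diethylaniline at about 190 °C (aromatic propargyl Claisen rearrangement, 1,5-hydrogen shift, oxa-6π electrocyclisation, with only C3' free) should give the 2H-chromene 7-(benzyloxy)-3-[7-(benzyloxy)-8-bromo-5-methoxy-2,2-dimethyl-2H-chromen-6-yl]-4H-chromen-4-one F3.
 - The conditions of step 8 then also saturate the C3=C4 bond of ring D and deliver 15.

2. Step 5. The hypervalent iodine reagent may be diverted before the 1,2-aryl shift, either by attack of the free ring-A phenol on the activated enone (aurone or flavone formation) or by electrophilic attack on the very electron-rich ring B. The fallback sets out from 7 and comes back at 9, and it ties the phenol up in a ring before the oxidation.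
 - NaOAc in refluxing EtOH should isomerise 7 to the flavanone tert-butyl 2-{3-(benzyloxy)-4-[7-(benzyloxy)-4-oxochroman-2-yl]-2-bromo-5-methoxyphenoxy}-2-methylpropanoate F4 (racemic).
 - Tl(NO3)3·3H2O in HC(OMe)3/MeOH with catalytic HClO4 should effect the 2,3-aryl shift and dehydrogenation to the isoflavone ester tert-butyl 2-{3-(benzyloxy)-4-[7-(benzyloxy)-4-oxo-4H-chromen-3-yl]-2-bromo-5-methoxyphenoxy}-2-methylpropanoate F5.
 - TFA/CH2Cl2 then gives 9.

3. Step 8. Over-reduction of the chromone C2=C3 bond to the isoflavanone may compete, or the hydrodebromination at the hindered, electron-rich C8 may stall. The fallback sets out from 14 and comes back at 15, and it separates the two tasks without hydrogen gas.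
 - BCl3 with pentamethylbenzene in CH2Cl2 at −78 °C should remove both benzyl groups to give the bromo diphenol 3-(8-bromo-7-hydroxy-5-methoxy-2,2-dimethylchroman-6-yl)-7-hydroxy-4H-chromen-4-one F6.
 - Homogeneous transfer hydrodebromination (Pd(OAc)2, PPh3, HCO2Na, DMF, 80 °C) should then give 15.

**Further compounds**

F1 | step 6 | 7-(benzyloxy)-3-[2-(benzyloxy)-3-bromo-6-methoxy-4-{[2-methyl-4-(triisopropylsilyl)but-3-yn-2-yl]oxy}phenyl]-4H-chromen-4-one | COc1cc(OC(C)(C)C#C[Si](C(C)C)(C(C)C)C(C)C)c(Br)c(OCc2ccccc2)c1-c1coc2cc(OCc3ccccc3)ccc2c1=O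
F2 | step 6 | 7-(benzyloxy)-3-{2-(benzyloxy)-3-bromo-6-methoxy-4-[(2-methylbut-3-yn-2-yl)oxy]phenyl}-4H-chromen-4-one | COc1cc(OC(C)(C)C#C)c(Br)c(OCc2ccccc2)c1-c1coc2cc(OCc3ccccc3)ccc2c1=O
F3 | step 6 | 7-(benzyloxy)-3-[7-(benzyloxy)-8-bromo-5-methoxy-2,2-dimethyl-2H-chromen-6-yl]-4H-chromen-4-one | COc1c2C=CC(C)(C)Oc2c(Br)c(OCc2ccccc2)c1-c1coc2cc(OCc3ccccc3)ccc2c1=O
F4 | step 5 | tert-butyl 2-{3-(benzyloxy)-4-[7-(benzyloxy)-4-oxochroman-2-yl]-2-bromo-5-methoxyphenoxy}-2-methylpropanoate (racemic) | COc1cc(OC(C)(C)C(=O)OC(C)(C)C)c(Br)c(OCc2ccccc2)c1C1CC(=O)c2ccc(OCc3ccccc3)cc2O1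
F5 | step 5 | tert-butyl 2-{3-(benzyloxy)-4-[7-(benzyloxy)-4-oxo-4H-chromen-3-yl]-2-bromo-5-methoxyphenoxy}-2-methylpropanoate | COc1cc(OC(C)(C)C(=O)OC(C)(C)C)c(Br)c(OCc2ccccc2)c1-c1coc2cc(OCc3ccccc3)ccc2c1=O
F6 | step 8 | 3-(8-bromo-7-hydroxy-5-methoxy-2,2-dimethylchroman-6-yl)-7-hydroxy-4H-chromen-4-one | COc1c2CCC(C)(C)Oc2c(Br)c(O)c1-c1coc2cc(O)ccc2c1=O
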